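The data were computed from invented constants, noise included.

Late in the maple run, target had fallen to 7 % at 20.0 d, from 21 % at 0.833 d. So target is lost as well as made.

| flask | solid substrate | partner | protic impurity | remark | time |
|---|---|---|---|---|---|
| oak | 0.050 M | 0.067 M (fed, over 2.0 h) | 0.015 M | run made earlier |  |
| maple | 0.050 M | 0.15 M (fed, over 2.0 h) | 0.015 M | run made earlier |  |
| birch | 0.075 M | 0.10 M (fed, over 2.0 h) | 0.015 M | run made earlier |  |
| flask | 0.050 M | 0.100 M (fed, over 2.0 h) | 0.0150 M |  | 15 d |

| run | time / d | target / % | solid substrate / % |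
|---|---|---|---|
| oak | 0.250 | 6 | 18 |
| oak | 0.833 | 9 | 5 |
| oak | 2.50 | 9 | 0 |
| oak | 6.00 | 8 | 1 |
| oak | 20.0 | 3 | 0 |
| maple | 0.250 | 11 | 12 |
| maple | 0.833 | 21 | 0 |
| maple | 2.50 | 20 | 1 |
| maple | 6.00 | 11 | 0 |
| maple | 20.0 | 7 | 0 |
| birch | 0.250 | 6 | 41 |
| birch | 0.833 | 7 | 31 |
| birch | 2.50 | 10 | 13 |
| birch | 6.00 | 11 | 0 |
| birch | 20.0 | 1 | 2 |

(scatter of a reading: 1.5 percentage points)

- at the start none of the solid substrate is in solution
- a reading or a percentage of target counts all its forms, free or not

1. the moment within 15 d at which there is most target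
2. the amount of target, in percent of the solid substrate charged, at that time

I compared the rates at one moment. I took the gain of target to go with [partner] and its loss to grow with [target]. At the peak the two match. So I expected the peak percentage to follow E, the equivalents of partner: charged [partner] over charged [solid substrate].

Oak had E = 1.34 and a highest reading of 9 %. Maple had 3.00 and 21 %. Birch had 1.33 and 11 %. Per equivalent these read 6.72 %, 7.00 % and 8.27 %. Their mean is g = 7.32 %, the peak percentage of target per equivalent of partner. Protic impurity was 0.0150 M in each run, so g holds that charge fixed.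

Was one number enough? For height, yes: oak and birch have nearly equal E, and their peaks differ by 2 percentage points against a scatter of 1.5 points. For time, no. Birch's highest reading came at 6.00 d, and at 2.50 d birch held more solid substrate than oak, 13 % against 0 %.

The flask has E = 2.00, so I reckoned 14.6 %. Its solid charge matches oak and maple, so I put the peak between 0.833 d and 2.50 d. The forecast gave 14.5 % (11 % to 18 %) at 1.5 d (0.8 d to 3 d): “Interpolating to 0.10 M gives about 14%”.

The flask reached its best, 15.3 %, at 1.12 d.

    solid substrate ⇌ dissolved substrate, rate k1*(cs1 - [dissolved substrate]) while solid is left; crystals form when [dissolved substrate] > cs1 (solubility = 26.0 mM, k = 1.50 h⁻¹)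
    dissolved substrate + partner ⇌ target (K = 3.90 M⁻¹, k = 0.410 M⁻¹ h⁻¹)
    dissolved substrate + target → side product A (k = 0.480 M⁻¹ h⁻¹)
    solid product ⇌ target, rate k4*(cs4 - [target]) while solid is left; crystals form when [target] > cs4 (solubility = 15.0 mM, k = 12.0 h⁻¹)
    solid substrate + protic impurity → quenched substrate (k = 26.0 M⁻¹ h⁻¹)
    solid substrate + target → side product B (k = 0.450 M⁻¹ h⁻¹)

At 2.25 d the flask still held 13.7 % of target. Its peak per equivalent was 7.65 %, against g of 7.32 %. The neighbour with 0.17 M of partner has E = 3.40, so g gives 24.9 %; that neighbour gave 23.1 %.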